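**Retrosynthetic overview**
- Ring A is a pentasubstituted benzene. C1 carries the ester carbon, C2, C4 and C5 carry OH, C6 carries CH3, and only C3 carries H. The C2–C5 segment therefore holds all three oxygens, and the C1–C6 edge with its ester and methyl group corresponds to a but-2-ynoate.
- Ring A is cut at C1–C2 and C5–C6. This is a [4+2] cycloaddition of a 1,1,3,4-tetraoxygenated butadiene with the but-2-ynoate of the ring B–ring C phenol. The crowded A–B ester is made beforehand as an unhindered alkynoate.
- The B–C ester comes from coupling two orsellinic acid derivatives: the ring B acid (2-OMe, 4-OMOM) and benzyl orsellinate, which is acylated at its non-chelated 4-OH.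
- Rings B and C are purchased as orsellinic acid. Ring A is the only ring formed, and it is formed last. One hydrogenolysis of three benzyl groups ends the route.

Key step: step 11

Remark: the target has no stereocentre. Orsellinic acid, but-2-ynoic acid and methyl 4-(benzyloxy)-3-oxobutanoate are taken as purchasable. Every ring is numbered with C1 at its carboxyl-bearing carbon.

**Step 1**
Reactants: 1 orsellinic acid (2,4-dihydroxy-6-methylbenzoic acid)
Product: 2 benzyl orsellinate (benzyl 2,4-dihydroxy-6-methylbenzoate)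
Conditions: BnBr (1.05 equiv), KHCO3, DMF, rt
Reagents that add atoms: benzyl bromide, BrCc1ccccc1
Why: Carboxylate O-alkylation (SN2), in which KHCO3 ionizes only the carboxylic acid so both phenols stay free, and room temperature avoids decarboxylation of 1.

**Step 2**
Reactants: 2 benzyl orsellinate
Product: 3 benzyl 2-hydroxy-4-(methoxymethoxy)-6-methylbenzoate
Conditions: MeOCH2Cl (1.05 equiv), iPr2NEt, CH2Cl2, 0 °C
Reagents that add atoms: chloromethyl methyl ether, COCCl
Why: Selective phenol acetalization (MOM ether formation), because the 2-OH is hydrogen-bonded to the ester carbonyl and only the more acidic, unhindered 4-OH reacts with one equivalent of reagent.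

**Step 3**
Reactants: 3 benzyl 2-hydroxy-4-(methoxymethoxy)-6-methylbenzoate
Product: 4 benzyl 2-methoxy-4-(methoxymethoxy)-6-methylbenzoate
Conditions: MeI, K2CO3, DMF, 40 °C
Reagents that add atoms: iodomethane, CI
Why: Williamson ether synthesis on the only remaining phenol, under conditions that leave the MOM acetal and the hindered benzyl ester untouched.

**Step 4**
Reactants: 4 benzyl 2-methoxy-4-(methoxymethoxy)-6-methylbenzoate
Product: 5 2-methoxy-4-(methoxymethoxy)-6-methylbenzoic acid
Conditions: H2 (1 atm), Pd/C (10 wt %), EtOAc, rt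
Reagents that add atoms: none
Why: Catalytic hydrogenolysis of the benzyl ester frees the di-ortho-substituted acid under neutral conditions, so no forcing saponification is needed and the MOM and methyl ethers survive.

**Step 5**
Reactants: 5 2-methoxy-4-(methoxymethoxy)-6-methylbenzoic acid; 2 benzyl orsellinate
Product: 6 benzyl 2-hydroxy-4-{[2-methoxy-4-(methoxymethoxy)-6-methylbenzoyl]oxy}-6-methylbenzoate
Conditions: DCC, DMAP (0.2 equiv), CH2Cl2, 0 °C → rt
Reagents that add atoms: none
Why: Steglich esterification, a standard way to form depside bonds, in which the free 4-OH of 2 is acylated in preference to the chelated, flanked 2-OH and the acid-free medium preserves the MOM group.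

**Step 6**
Reactants: 6 benzyl 2-hydroxy-4-{[2-methoxy-4-(methoxymethoxy)-6-methylbenzoyl]oxy}-6-methylbenzoate
Product: 7 benzyl 2-(benzyloxy)-4-{[2-methoxy-4-(methoxymethoxy)-6-methylbenzoyl]oxy}-6-methylbenzoate
Conditions: BnBr, K2CO3, acetone, reflux
Reagents that add atoms: benzyl bromide, BrCc1ccccc1
Why: Williamson benzylation of the last free phenol in dry acetone, where the di-ortho-substituted depside carbonyl is shielded from attack, removes the only acidic proton that could quench the diene later.

**Step 7**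
Reactants: 7 benzyl 2-(benzyloxy)-4-{[2-methoxy-4-(methoxymethoxy)-6-methylbenzoyl]oxy}-6-methylbenzoate
Product: 8 benzyl 2-(benzyloxy)-4-[(4-hydroxy-2-methoxy-6-methylbenzoyl)oxy]-6-methylbenzoate (ring B–ring C phenol)
Conditions: CF3CO2H–CH2Cl2 (1:4), trace H2O, 0 °C → rt
Reagents that add atoms: none
Why: Acid-catalysed acetal hydrolysis cleaves the aryl MOM ether quickly, while benzyl ether, benzyl ester and aryl ester are stable to cold trifluoroacetic acid.

**Step 8**
Reactants: 8 ring B–ring C phenol; 9 but-2-ynoic acid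
Product: 10 benzyl 2-(benzyloxy)-4-{[4-(but-2-ynoyloxy)-2-methoxy-6-methylbenzoyl]oxy}-6-methylbenzoate (dienophile)
Conditions: DCC, DMAP (5 mol %), CH2Cl2, −10 → 0 °C
Reagents that add atoms: none
Why: Steglich esterification of a sterically undemanding alkynoic acid with the single free phenol, kept cold and low in DMAP so that isomerization to the allenoate is suppressed.

**Step 9**
Reactants: 11 methyl 4-(benzyloxy)-3-oxobutanoate
Product: 12 methyl 4-(benzyloxy)-3-(trimethylsilyloxy)but-2-enoate (E/Z mixture)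
Conditions: Me3SiCl, Et3N, toluene, rt
Reagents that add atoms: chlorotrimethylsilane, C[Si](C)(C)Cl
Why: Silyl enol ether formation from the enolized β-keto ester under amine base, where the E/Z composition does not matter because this C2=C3 bond becomes the central single bond of the diene.

**Step 10**
Reactants: 12 methyl 4-(benzyloxy)-3-(trimethylsilyloxy)but-2-enoate
Product: 14 (1Z,3Z)-4-(benzyloxy)-1-methoxy-1,3-bis(trimethylsilyloxy)buta-1,3-diene, via lithium dienolate 13 (not isolated)
Conditions: LiN(iPr)2 (LDA, commercial solution), THF, −78 °C; Me3SiCl, −78 → 0 °C; hexane, filtration under Ar, used crude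
Reagents that add atoms: chlorotrimethylsilane, C[Si](C)(C)Cl
Why: Vinylogous (γ) deprotonation of a β-silyloxy enoate and O-silylation of the dienolate is the standard two-stage entry to 1,3-bis(silyloxy)dienes, and allylic strain against the C1=C2 unit should place OBn trans to C2, which is the (3Z) geometry.

**Step 11**
Reactants: 10 but-2-ynoate of the ring B–ring C phenol; 14 (1Z,3Z)-4-(benzyloxy)-1-methoxy-1,3-bis(trimethylsilyloxy)buta-1,3-diene
Product: 18 benzyl 2-(benzyloxy)-4-{[4-({5-(benzyloxy)-2,4-dihydroxy-6-methylbenzoyl}oxy)-2-methoxy-6-methylbenzoyl]oxy}-6-methylbenzoate (tribenzyl-protected target), via cyclohexa-1,4-diene cycloadduct 15 (not isolated), via cyclohexa-2,5-dienone 16 (not isolated), via 4-O-trimethylsilyl arene 17 (not isolated)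
Conditions: 14 (4 equiv, in portions), toluene (1 M), sealed tube, 130 °C; then 1 M HCl, THF, 0 °C
Reagents that add atoms: none
Why: This is a thermal, normal-electron-demand and strongly asynchronous Diels–Alder reaction: the two C1 oxygens and the C3 silyloxy group of 14 all polarize the diene towards C4 and outweigh the opposing 4-benzyloxy donor, so C4 attacks the electrophilic, methyl-bearing β-carbon of ynoate 10 (ring A bond C5–C6) while the ketene-acetal carbon C1 closes onto the α-carbon (bond C1–C2). Ring A is closed in this single intermolecular [4+2] event as the six-membered cyclohexa-1,4-diene 15. The mixed methyl silyl ketal at C2 of 15 then collapses with loss of MeOSiMe3 to the cross-conjugated dienone 16, whose C5 hydrogen shifts to oxygen to give phenol 17, so the arene oxidation level is reached without an oxidant and with the C5 benzyloxy group retained; dilute acid finally hydrolyses the 4-O-silyl ether. The closest known reaction type is the cycloaddition–aromatization of 1-alkoxy-1,3-bis(silyloxy)buta-1,3-dienes with alk-2-ynoates (β-alkyl ynoates included, at 120–160 °C) to give 6-alkylresorcylates. No stereocentre survives: C2 and C5 of 15 (OMe and OBn cis by suprafacial addition of the two outside substituents) are both flattened, and the only geometric requirement is the (3Z) double bond of 14, which holds OBn on the outside of the s-cis diene. The step needs regioselectivity (set by the matched polarization described, which puts 2-OH beside the ester and OBn beside the methyl), chemoselectivity for the alkyne over the three ester carbonyls (no Lewis acid is present and 10 has no free OH to protonate the ketene acetal), and expulsion of methoxy instead of silyloxy from C2 (the labile O–Si bond makes the silyloxy oxygen the one that becomes the carbonyl).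

**Step 12**
Reactants: 18 tribenzyl-protected target
Product: 19 2-hydroxy-4-{[2-methoxy-6-methyl-4-(2,4,5-trihydroxy-6-methylbenzoyloxy)benzoyl]oxy}-6-methylbenzoic acid
Conditions: H2 (1 atm), Pd/C (10 wt %), EtOAc–THF, rt; filtration and concentration under Ar
Reagents that add atoms: none
Why: Catalytic hydrogenolysis removes the two benzyl ethers and the benzyl ester in one neutral, reducing operation, and the alcohol-free solvent and exclusion of air protect the depside esters from alcoholysis and the 1,2,4-trihydroxyarene from oxidation.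

**Compound list**
1 | orsellinic acid | Cc1cc(O)cc(O)c1C(=O)O | starting material
2 | benzyl orsellinate | Cc1cc(O)cc(O)c1C(=O)OCc1ccccc1 | intermediate
3 | benzyl 2-hydroxy-4-(methoxymethoxy)-6-methylbenzoate | COCOc1cc(C)c(C(=O)OCc2ccccc2)c(O)c1 | intermediate
4 | benzyl 2-methoxy-4-(methoxymethoxy)-6-methylbenzoate | COCOc1cc(C)c(C(=O)OCc2ccccc2)c(OC)c1 | intermediate
5 | 2-methoxy-4-(methoxymethoxy)-6-methylbenzoic acid | COCOc1cc(C)c(C(=O)O)c(OC)c1 | intermediate
6 | benzyl 2-hydroxy-4-{[2-methoxy-4-(methoxymethoxy)-6-methylbenzoyl]oxy}-6-methylbenzoate | COCOc1cc(C)c(C(=O)Oc2cc(C)c(C(=O)OCc3ccccc3)c(O)c2)c(OC)c1 | intermediate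
7 | benzyl 2-(benzyloxy)-4-{[2-methoxy-4-(methoxymethoxy)-6-methylbenzoyl]oxy}-6-methylbenzoate | COCOc1cc(C)c(C(=O)Oc2cc(C)c(C(=O)OCc3ccccc3)c(OCc3ccccc3)c2)c(OC)c1 | intermediate
8 | benzyl 2-(benzyloxy)-4-[(4-hydroxy-2-methoxy-6-methylbenzoyl)oxy]-6-methylbenzoate (ring B–ring C phenol) | Oc1cc(C)c(C(=O)Oc2cc(C)c(C(=O)OCc3ccccc3)c(OCc3ccccc3)c2)c(OC)c1 | intermediate
9 | but-2-ynoic acid | CC#CC(=O)O | starting material
10 | benzyl 2-(benzyloxy)-4-{[4-(but-2-ynoyloxy)-2-methoxy-6-methylbenzoyl]oxy}-6-methylbenzoate | CC#CC(=O)Oc1cc(C)c(C(=O)Oc2cc(C)c(C(=O)OCc3ccccc3)c(OCc3ccccc3)c2)c(OC)c1 | intermediate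
11 | methyl 4-(benzyloxy)-3-oxobutanoate | COC(=O)CC(=O)COCc1ccccc1 | starting material
12 | methyl 4-(benzyloxy)-3-(trimethylsilyloxy)but-2-enoate (E/Z mixture, geometry left open) | COC(=O)C=C(COCc1ccccc1)O[Si](C)(C)C | intermediate
13 | lithium (1E,3Z)-4-(benzyloxy)-1-methoxy-3-(trimethylsilyloxy)buta-1,3-dien-1-olate | CO/C([O-])=C/C(O[Si](C)(C)C)=C/OCc1ccccc1.[Li+] | intermediate
14 | (1Z,3Z)-4-(benzyloxy)-1-methoxy-1,3-bis(trimethylsilyloxy)buta-1,3-diene | CO/C(O[Si](C)(C)C)=C/C(O[Si](C)(C)C)=C/OCc1ccccc1 | intermediate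
15 | cyclohexa-1,4-diene cycloadduct (racemic, one enantiomer drawn; ring A C2 carries OMe and OSiMe3, C5 carries H and OBn, OMe and OBn cis) | CC1=C(C(=O)Oc2cc(C)c(C(=O)Oc3cc(C)c(C(=O)OCc4ccccc4)c(OCc4ccccc4)c3)c(OC)c2)[C@](OC)(O[Si](C)(C)C)C=C(O[Si](C)(C)C)[C@H]1OCc1ccccc1 | intermediate
16 | cyclohexa-2,5-dienone (racemic, one enantiomer drawn; C2 carbonyl, C5 carries H and OBn) | CC1=C(C(=O)Oc2cc(C)c(C(=O)Oc3cc(C)c(C(=O)OCc4ccccc4)c(OCc4ccccc4)c3)c(OC)c2)C(=O)C=C(O[Si](C)(C)C)[C@H]1OCc1ccccc1 | intermediate
17 | 4-O-trimethylsilyl ether of 18 | Cc1c(OCc2ccccc2)c(O[Si](C)(C)C)cc(O)c1C(=O)Oc1cc(C)c(C(=O)Oc2cc(C)c(C(=O)OCc3ccccc3)c(OCc3ccccc3)c2)c(OC)c1 | intermediate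
18 | tribenzyl-protected target (ring A 5-OBn, 2-OH and 4-OH free; ring C 2-OBn and CO2Bn) | Cc1c(OCc2ccccc2)c(O)cc(O)c1C(=O)Oc1cc(C)c(C(=O)Oc2cc(C)c(C(=O)OCc3ccccc3)c(OCc3ccccc3)c2)c(OC)c1 | intermediate
19 | 2-hydroxy-4-{[2-methoxy-6-methyl-4-(2,4,5-trihydroxy-6-methylbenzoyloxy)benzoyl]oxy}-6-methylbenzoic acid | COc1cc(OC(=O)c2c(O)cc(O)c(O)c2C)cc(C)c1C(=O)Oc1cc(C)c(C(=O)O)c(O)c1 | target

**Total step count:** 12
**Longest linear sequence:** 10 steps (steps 1–8, 11, 12) from orsellinic acid. The diene branch (steps 9, 10) joins at step 11.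

**Steps most likely to fail**

1. **Step 11.** The cycloaddition may be too slow, because a substituted diene terminus has to bond to a methyl-bearing alkyne carbon. Thermal silyl migration and decomposition of the ketene acetal could then consume the diene before it adds.
   - The fallback gives up the ring construction and acylates the phenol with a preformed ring A acid. It sets out from 2, with 8 as coupling partner, and comes back at 19.
   - Elbs persulfate oxidation of 2 (K2S2O8, aq. NaOH, rt) attacks para to the 2-phenoxide, that is at C5. This gives potassium 3-[(benzyloxy)carbonyl]-4,6-dihydroxy-2-methylphenyl sulfate F1.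
   - Warm dilute HCl hydrolyses F1 to benzyl 2,4,5-trihydroxy-6-methylbenzoate F2.
   - Exhaustive benzylation (BnBr, K2CO3, DMF, under Ar) gives benzyl 2,4,5-tris(benzyloxy)-6-methylbenzoate F3.
   - Saponification (KOH, DMSO–H2O, 90 °C) gives 2,4,5-tris(benzyloxy)-6-methylbenzoic acid F4.
   - Steglich coupling of F4 with 8 (DCC, DMAP, CH2Cl2) gives the pentabenzyl tridepside F5. Its hydrogenolysis (H2, Pd/C, EtOAc–THF) delivers 19.

2. **Step 10.** γ-Deprotonation may be incomplete or accompanied by C-silylation. The trimethylsilyl ketene acetal may hydrolyse during isolation, and the C3=C4 geometry may erode.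
   - The fallback replaces the lithium dienolate chemistry by soft enolization and uses a more robust silyl group. It sets out from 11 and comes back at 18.
   - Double silylation of 11 (tBuMe2SiOTf, 2.3 equiv, Et3N, Et2O, 0 °C) gives (1Z,3Z)-4-(benzyloxy)-1-methoxy-1,3-bis(tert-butyldimethylsilyloxy)buta-1,3-diene F6. This diene tolerates handling and prolonged heating.
   - Heating F6 with 10 as in step 11 gives the bis-TBS cycloadduct F7.
   - F7 sheds MeOSiMe2tBu to give the TBS dienone F8, which tautomerizes to the 4-O-TBS arene F9.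
   - Et3N·3HF in THF then releases 18.

3. **Step 6.** Alkylation of the chelated, flanked phenol may be slow. During long heating with base, phenoxide-mediated transesterification could scramble the depside link.
   - The fallback installs the benzyl ether before the coupling. It sets out from 3 and comes back at 7.
   - Benzylation of 3 (BnBr, K2CO3, DMF) gives benzyl 2-(benzyloxy)-4-(methoxymethoxy)-6-methylbenzoate F10.
   - CF3CO2H–CH2Cl2 removes the acetal to give benzyl 2-(benzyloxy)-4-hydroxy-6-methylbenzoate F11.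
   - Steglich coupling of F11, which has a single free hydroxyl, with acid 5 gives 7 directly.

**Further compounds**
F1 | step 11 | potassium 3-[(benzyloxy)carbonyl]-4,6-dihydroxy-2-methylphenyl sulfate | Cc1c(OS(=O)(=O)[O-])c(O)cc(O)c1C(=O)OCc1ccccc1.[K+]
F2 | step 11 | benzyl 2,4,5-trihydroxy-6-methylbenzoate | Cc1c(O)c(O)cc(O)c1C(=O)OCc1ccccc1
F3 | step 11 | benzyl 2,4,5-tris(benzyloxy)-6-methylbenzoate | Cc1c(OCc2ccccc2)c(OCc2ccccc2)cc(OCc2ccccc2)c1C(=O)OCc1ccccc1
F4 | step 11 | 2,4,5-tris(benzyloxy)-6-methylbenzoic acid | Cc1c(OCc2ccccc2)c(OCc2ccccc2)cc(OCc2ccccc2)c1C(=O)O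
F5 | step 11 | pentabenzyl tridepside (ring A 2,4,5-tris-OBn; ring C 2-OBn and CO2Bn) | Cc1c(OCc2ccccc2)c(OCc2ccccc2)cc(OCc2ccccc2)c1C(=O)Oc1cc(C)c(C(=O)Oc2cc(C)c(C(=O)OCc3ccccc3)c(OCc3ccccc3)c2)c(OC)c1
F6 | step 10 | (1Z,3Z)-4-(benzyloxy)-1-methoxy-1,3-bis(tert-butyldimethylsilyloxy)buta-1,3-diene | CO/C(O[Si](C)(C)C(C)(C)C)=C/C(O[Si](C)(C)C(C)(C)C)=C/OCc1ccccc1
F7 | step 10 | bis-TBS cycloadduct (racemic, one enantiomer drawn) | CC1=C(C(=O)Oc2cc(C)c(C(=O)Oc3cc(C)c(C(=O)OCc4ccccc4)c(OCc4ccccc4)c3)c(OC)c2)[C@](OC)(O[Si](C)(C)C(C)(C)C)C=C(O[Si](C)(C)C(C)(C)C)[C@H]1OCc1ccccc1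
F8 | step 10 | TBS dienone (racemic, one enantiomer drawn) | CC1=C(C(=O)Oc2cc(C)c(C(=O)Oc3cc(C)c(C(=O)OCc4ccccc4)c(OCc4ccccc4)c3)c(OC)c2)C(=O)C=C(O[Si](C)(C)C(C)(C)C)[C@H]1OCc1ccccc1
F9 | step 10 | 4-O-TBS arene (4-O-tert-butyldimethylsilyl ether of 18) | Cc1c(OCc2ccccc2)c(O[Si](C)(C)C(C)(C)C)cc(O)c1C(=O)Oc1cc(C)c(C(=O)Oc2cc(C)c(C(=O)OCc3ccccc3)c(OCc3ccccc3)c2)c(OC)c1
F10 | step 6 | benzyl 2-(benzyloxy)-4-(methoxymethoxy)-6-methylbenzoate | COCOc1cc(C)c(C(=O)OCc2ccccc2)c(OCc2ccccc2)c1
F11 | step 6 | benzyl 2-(benzyloxy)-4-hydroxy-6-methylbenzoate | Cc1cc(O)cc(OCc2ccccc2)c1C(=O)OCc1ccccc1
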